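**Plan**

1. Retrosynthesis: the ester-bearing cyclohexene is opened at its two ring-fusion σ bonds (retro-Diels–Alder). This leaves a bicyclo[4.2.0]octa-2,4-diene whose cyclobutane carries the decenyl chain and a CH2–dienoate arm, trans to each other. The arm is then cut at its two C=C bonds (HWE, one-carbon homologation). Last, the chain is cut between its first and second carbon counted from the cyclobutane, with the first carbon at the acyl level.
2. Enabling feature: the two carbons that hang on adjacent cyclobutane carbons (C1 of the chain, and the CH2 that later closes the cyclopentane) are the two carbonyl carbons of a cis-cyclobutane-1,2-dicarboxylic anhydride. With the cyclohexadiene fused to the opposite cyclobutane edge, this anhydride is meso.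
3. Forward: cyclobutene ([2+2] photocycloaddition) → fused cyclohexene (Diels–Alder) → cyclohexadiene → chain joined by catalytic desymmetrising alkylation of the anhydride → C8 epimerised and the ketone oxygen removed → dienoate arm built → thermal valence isomerisation and intramolecular Diels–Alder reaction close the cyclopentane and the second cyclohexene together.
4. Stereochemistry: the absolute configuration comes from the catalyst's choice between the two enantiotopic carbonyls. The trans pair on the cyclobutane comes from thermodynamic epimerisation α to the ketone. The six remaining centres come from substrate-controlled pericyclic steps, and the E alkenes from Na/NH3 and HWE.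

Key step: step 9

Remark (assumption): the sense of induction of the Pd–Josiphos catalyst on this new anhydride cannot be assigned in advance. Both ligand antipodes are commercial, and the route is written for the antipode that gives 13 as drawn, to be fixed by a pilot run.

Remark (descriptors): in the bicyclo[4.2.0]octa-2,4-dienes, C7 carries the carboxyl-derived group and C8 the chain. "endo" means on the same side of the cyclobutane as the six-membered ring, and "exo" means the opposite side.

**Route**

Step 1
Reactants: 1 oct-7-yn-1-ol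
Product: 2 non-7-yn-1-ol
Conditions: n-BuLi (2.1 equiv), THF/DMPU, −78 → −20 °C; MeI (1.0 equiv), −78 °C → rt; H2O
Reagents that add atoms: iodomethane CI
Why: Double deprotonation gives the alkoxide–acetylide dianion, whose carbon terminus is the better nucleophile, so one equivalent of MeI should C-methylate the alkyne (acetylide alkylation); no stereocentre is involved.

Step 2
Reactants: 2 non-7-yn-1-ol
Product: 3 (E)-non-7-en-1-ol
Conditions: Na (4 equiv), NH3(l)/THF, −33 °C; then NH4Cl
Reagents that add atoms: none
Why: Dissolving-metal reduction of the internal alkyne runs through the trans vinyl radical anion and should give the E alkene with high selectivity, the alkoxide being inert.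

Step 3
Reactants: 3 (E)-non-7-en-1-ol
Product: 4 (E)-9-iodonon-2-ene
Conditions: PPh3, I2, imidazole, CH2Cl2, 0 °C → rt
Reagents that add atoms: iodine II
Why: Appel-type iodination converts the primary alcohol into the iodide by SN2 on the alkoxyphosphonium ion without touching the alkene.

Step 4
Reactants: 4 (E)-9-iodonon-2-ene
Product: 5 bis[(E)-non-7-en-1-yl]zinc
Conditions: Et2Zn (neat, 3 equiv), CuI (0.3 mol%), 50 °C; volatiles removed at 50 °C/0.1 mmHg; used as a THF solution
Reagents that add atoms: diethylzinc CC[Zn]CC
Why: Copper-catalysed iodine–zinc exchange is driven to the salt-free dialkylzinc by distilling off EtI and excess Et2Zn, and the remote E alkene is inert to a primary alkylzinc.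

Step 5
Reactants: 6 maleic anhydride; 7 acetylene
Product: 8 cis-cyclobut-3-ene-1,2-dicarboxylic anhydride (meso)
Conditions: acetylene (sat.), acetophenone (sens.), EtOAc, hν (Hg lamp, Pyrex), −60 °C
Reagents that add atoms: none
Why: Triplet-sensitised [2+2] photocycloaddition of maleic anhydride to acetylene keeps the cis anhydride fusion, which fixes the cis (meso) relationship of the two future side-chain carbons.

Step 6
Reactants: 8 cis-cyclobut-3-ene-1,2-dicarboxylic anhydride; 9 buta-1,3-diene
Product: 10 cis-anti-cis-bicyclo[4.2.0]oct-3-ene-7,8-dicarboxylic anhydride (meso)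
Conditions: butadiene (5 equiv), BHT (cat.), PhMe, sealed tube, 110 °C
Reagents that add atoms: none
Why: The strained cyclobutene acts as dienophile in a thermal Diels–Alder reaction; suprafacial addition sets the two ring-fusion centres cis and the diene should approach the convex face anti to the anhydride, so the adduct stays meso.

Step 7
Reactants: 10 cis-anti-cis-bicyclo[4.2.0]oct-3-ene-7,8-dicarboxylic anhydride
Product: 11 trans-3,4-dibromobicyclo[4.2.0]octane-7,8-dicarboxylic anhydride (racemic)
Conditions: Br2 (1.05 equiv), CH2Cl2, −78 → 0 °C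
Reagents that add atoms: bromine BrBr
Why: Anti addition of bromine through the bromonium ion to the only alkene gives the trans dibromide set up for double E2, the anhydride being inert.

Step 8
Reactants: 11 trans-3,4-dibromobicyclo[4.2.0]octane-7,8-dicarboxylic anhydride
Product: 12 cis-anti-cis-bicyclo[4.2.0]octa-2,4-diene-7,8-dicarboxylic anhydride (meso)
Conditions: DBU (2.3 equiv), THF, 0 → 50 °C; DBU·HBr filtered off under N2, no aqueous work-up
Reagents that add atoms: none
Why: Two successive anti-periplanar E2 eliminations with the amidine base take the ring CH2 protons next to each bromide and should give the conjugated 2,4-diene, which is again meso; the non-aqueous work-up is chosen so that the anhydride survives.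

Step 9
Reactants: 12 cis-anti-cis-bicyclo[4.2.0]octa-2,4-diene-7,8-dicarboxylic anhydride; 5 bis[(E)-non-7-en-1-yl]zinc
Product: 13 7,8-cis-8-[(E)-dec-8-enoyl]bicyclo[4.2.0]octa-2,4-diene-7-carboxylic acid (both groups exo; single enantiomer)
Conditions: Pd(OAc)2 (5 mol%), Josiphos SL-J001 (6 mol%, antipode per the remark), 4-fluorostyrene (0.5 equiv), 5 (1.2 equiv), THF, 0 °C → rt; then 1 M HCl
Reagents that add atoms: none
Why: Pd(0)–Josiphos inserts into one of the two enantiotopic acyl C–O bonds of the meso anhydride to give an acyl-Pd(II) carboxylate, the nonenyl group is transferred from zinc, and C(acyl)–C(sp3) reductive elimination forms the ketone and releases the zinc carboxylate. The closest known reaction type is the Pd- or Ni-catalysed enantioselective alkylation of meso succinic anhydrides with diorganozinc reagents (an acyl Negishi coupling). No ring is closed; the anhydride ring is opened. No new stereocentre is created, but the chiral catalyst decides which of C7 and C8 becomes the ketone-bearing carbon, and this one choice fixes the absolute configuration of all eight stereocentres of the target. The step needs enantiotopic-group selection (ligand control in the oxidative addition), mono-addition (dialkylzincs do not add to the ketone or the carboxylate) and reductive elimination faster than β-hydride elimination (bidentate ferrocenyl diphosphine, styrene additive); the ring diene is a weaker ligand than the diphosphine and the E alkene of the zinc reagent is remote. The ketone oxygen is a temporary helper: it makes C8 epimerisable in step 10 and is removed in steps 11–13.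

Step 10
Reactants: 13 7,8-cis-8-[(E)-dec-8-enoyl]bicyclo[4.2.0]octa-2,4-diene-7-carboxylic acid
Product: 15 methyl 7,8-trans-8-[(E)-dec-8-enoyl]bicyclo[4.2.0]octa-2,4-diene-7-carboxylate (acyl endo; ester exo), via cis keto ester 14 (not isolated)
Conditions: TMSCHN2, PhMe/MeOH (4:1), 0 °C; concentrate; NaOMe (0.2 equiv), MeOH, 0 °C → rt; AcOH quench; recovered 14 is resubmitted
Reagents that add atoms: trimethylsilyldiazomethane C[Si](C)(C)C=[N+]=[N-]
Why: O-Methylation of the acid by the diazoalkane is followed by methoxide-mediated enolisation of the ring CH α to the ketone (thermodynamic epimerisation), which should relieve the eclipsed cis-1,2-diacyl arrangement on the cyclobutane and set C8 trans to C7, while the less acidic ester α-CH at C7 stays untouched under catalytic base so that the enantiomeric purity is kept.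

Step 11
Reactants: 15 methyl 7,8-trans-8-[(E)-dec-8-enoyl]bicyclo[4.2.0]octa-2,4-diene-7-carboxylate
Product: 16 methyl 7,8-trans-8-[(E)-1-hydroxydec-8-en-1-yl]bicyclo[4.2.0]octa-2,4-diene-7-carboxylate (carbinol epimers)
Conditions: NaBH4 (1.5 equiv), MeOH, −20 → 0 °C
Reagents that add atoms: none
Why: Chemoselective borohydride reduction of the ketone beside the methyl ester; the new carbinol centre is removed in step 13 and the trans arrangement prevents lactonisation.

Step 12
Reactants: 16 methyl 7,8-trans-8-[(E)-1-hydroxydec-8-en-1-yl]bicyclo[4.2.0]octa-2,4-diene-7-carboxylate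
Product: 17 methyl 7,8-trans-8-[(E)-1-(methylsulfonyloxy)dec-8-en-1-yl]bicyclo[4.2.0]octa-2,4-diene-7-carboxylate
Conditions: MsCl, Et3N, CH2Cl2, 0 °C; used crude
Reagents that add atoms: methanesulfonyl chloride CS(Cl)(=O)=O
Why: Standard sulfonylation of the secondary alcohol installs the leaving group for hydride displacement.

Step 13
Reactants: 17 methyl 7,8-trans-8-[(E)-1-(methylsulfonyloxy)dec-8-en-1-yl]bicyclo[4.2.0]octa-2,4-diene-7-carboxylate
Product: 18 {7,8-trans-8-[(E)-dec-8-en-1-yl]bicyclo[4.2.0]octa-2,4-dien-7-yl}methanol (decenyl endo; CH2OH exo)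
Conditions: LiBHEt3 (4 equiv), THF, 0 → 40 °C; H2O
Reagents that add atoms: none
Why: Lithium triethylborohydride should displace the secondary mesylate by a two-electron SN2 path (a radical or cation at this carbon would open or expand the diene-flanked cyclobutane) and at the same time reduce the ester to the primary alcohol, the trans geometry excluding intramolecular ether formation.

Step 14
Reactants: 18 {7,8-trans-8-[(E)-dec-8-en-1-yl]bicyclo[4.2.0]octa-2,4-dien-7-yl}methanol
Product: 19 7,8-trans-8-[(E)-dec-8-en-1-yl]bicyclo[4.2.0]octa-2,4-diene-7-carbaldehyde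
Conditions: Dess–Martin periodinane (1.3 equiv), CH2Cl2, 0 °C → rt
Reagents that add atoms: none
Why: Dess–Martin oxidation stops at the aldehyde under near-neutral conditions, and the exo aldehyde trans to the C8 chain is the more stable epimer, so C7 is not at risk.

Step 15
Reactants: 19 7,8-trans-8-[(E)-dec-8-en-1-yl]bicyclo[4.2.0]octa-2,4-diene-7-carbaldehyde
Product: 21 2-{7,8-trans-8-[(E)-dec-8-en-1-yl]bicyclo[4.2.0]octa-2,4-dien-7-yl}acetaldehyde, via methyl enol ether 20 (not isolated)
Conditions: MeOCH2PPh3Cl, KHMDS, THF, 0 °C; 19, −78 → 0 °C; then 1 M HCl, THF, rt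
Reagents that add atoms: (methoxymethyl)triphenylphosphonium chloride COC[P+](c1ccccc1)(c1ccccc1)c1ccccc1.[Cl-]; water O
Why: Wittig reaction with the methoxymethylene ylide gives the enol ether, whose mild acid hydrolysis should deliver the one-carbon-homologated aldehyde without affecting any stereocentre.

Step 16
Reactants: 21 2-{7,8-trans-8-[(E)-dec-8-en-1-yl]bicyclo[4.2.0]octa-2,4-dien-7-yl}acetaldehyde; 22 methyl (E)-4-(dimethoxyphosphoryl)but-2-enoate
Product: 23 methyl (2E,4E)-6-{7,8-trans-8-[(E)-dec-8-en-1-yl]bicyclo[4.2.0]octa-2,4-dien-7-yl}hexa-2,4-dienoate (decenyl endo; dienoate arm exo)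
Conditions: 22, LiHMDS, THF, −78 °C; then 21, −78 → 0 °C
Reagents that add atoms: none
Why: Horner–Wadsworth–Emmons olefination with the lithiated 4-phosphonocrotonate should give the (2E,4E)-dienoate under the usual control of stabilised phosphonate anions.

Step 17
Reactants: 23 methyl (2E,4E)-6-{7,8-trans-8-[(E)-dec-8-en-1-yl]bicyclo[4.2.0]octa-2,4-dien-7-yl}hexa-2,4-dienoate
Product: 26 CNP0133550.1 (the tetracyclic methyl ester: cyclobutane/cyclohexene/cyclopentane/cyclohexene cage with the (E)-dec-8-enyl chain on the cyclobutane), via trans-cyclooctatriene valence isomer 24 (not isolated), via endo-dienoate bicyclooctadiene 25 (not isolated)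
Conditions: PhMe (0.01 M), BHT (cat.), 105 °C, sealed tube, dark
Reagents that add atoms: none
Why: Thermal disrotatory 6π opening to the trans-7,8-disubstituted cyclooctatriene and re-closure on the other face interconvert 23 and 25, and only 25, with the dienoate arm endo, can undergo the intramolecular Diels–Alder reaction of its (E,E)-diene with the proximal ring alkene (Curtin–Hammett funnel), the three-atom tether forcing addition to the concave face in the exo mode so that the four new centres follow from the two cyclobutane centres.

**Compound list**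

1 | oct-7-yn-1-ol | C#CCCCCCCO | starting material
2 | non-7-yn-1-ol | CC#CCCCCCCO | intermediate
3 | (E)-non-7-en-1-ol | C/C=C/CCCCCCO | intermediate
4 | (E)-9-iodonon-2-ene | C/C=C/CCCCCCI | intermediate
5 | bis[(E)-non-7-en-1-yl]zinc | C/C=C/CCCCCC[Zn]CCCCCC/C=C/C | intermediate
6 | maleic anhydride | O=C1OC(=O)C=C1 | starting material
7 | acetylene | C#C | starting material
8 | cis-cyclobut-3-ene-1,2-dicarboxylic anhydride (meso) | O=C3[C@H]1C=C[C@H]1C(=O)O3 | intermediate
9 | buta-1,3-diene | C=CC=C | starting material
10 | cis-anti-cis-bicyclo[4.2.0]oct-3-ene-7,8-dicarboxylic anhydride (meso; anhydride anti to the six-membered ring) | O=C3[C@H]1[C@@H]2CC=CC[C@@H]2[C@H]1C(=O)O3 | intermediate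
11 | trans-3,4-dibromobicyclo[4.2.0]octane-7,8-dicarboxylic anhydride (racemic; one enantiomer drawn) | O=C3[C@H]1[C@@H]2C[C@@H](Br)[C@H](Br)C[C@@H]2[C@H]1C(=O)O3 | intermediate
12 | cis-anti-cis-bicyclo[4.2.0]octa-2,4-diene-7,8-dicarboxylic anhydride (meso) | O=C3[C@H]1[C@@H]2C=CC=C[C@@H]2[C@H]1C(=O)O3 | intermediate
13 | 7,8-cis-8-[(E)-dec-8-enoyl]bicyclo[4.2.0]octa-2,4-diene-7-carboxylic acid (both exo) | C/C=C/CCCCCCC(=O)[C@H]1[C@@H]2C=CC=C[C@@H]2[C@H]1C(=O)O | intermediate
14 | methyl 7,8-cis-8-[(E)-dec-8-enoyl]bicyclo[4.2.0]octa-2,4-diene-7-carboxylate (both exo) | C/C=C/CCCCCCC(=O)[C@H]1[C@@H]2C=CC=C[C@@H]2[C@H]1C(=O)OC | intermediate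
15 | methyl 7,8-trans-8-[(E)-dec-8-enoyl]bicyclo[4.2.0]octa-2,4-diene-7-carboxylate (acyl endo, ester exo) | C/C=C/CCCCCCC(=O)[C@@H]1[C@@H]2C=CC=C[C@@H]2[C@H]1C(=O)OC | intermediate
16 | methyl 7,8-trans-8-[(E)-1-hydroxydec-8-en-1-yl]bicyclo[4.2.0]octa-2,4-diene-7-carboxylate (carbinol epimers) | C/C=C/CCCCCCC(O)[C@@H]1[C@@H]2C=CC=C[C@@H]2[C@H]1C(=O)OC | intermediate
17 | methyl 7,8-trans-8-[(E)-1-(methylsulfonyloxy)dec-8-en-1-yl]bicyclo[4.2.0]octa-2,4-diene-7-carboxylate | C/C=C/CCCCCCC(OS(C)(=O)=O)[C@@H]1[C@@H]2C=CC=C[C@@H]2[C@H]1C(=O)OC | intermediate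
18 | {7,8-trans-8-[(E)-dec-8-en-1-yl]bicyclo[4.2.0]octa-2,4-dien-7-yl}methanol | C/C=C/CCCCCCC[C@@H]1[C@@H]2C=CC=C[C@@H]2[C@H]1CO | intermediate
19 | 7,8-trans-8-[(E)-dec-8-en-1-yl]bicyclo[4.2.0]octa-2,4-diene-7-carbaldehyde | C/C=C/CCCCCCC[C@@H]1[C@@H]2C=CC=C[C@@H]2[C@H]1C=O | intermediate
20 | 7,8-trans-8-[(E)-dec-8-en-1-yl]-7-(2-methoxyethenyl)bicyclo[4.2.0]octa-2,4-diene (E/Z) | C/C=C/CCCCCCC[C@@H]1[C@@H]2C=CC=C[C@@H]2[C@H]1C=COC | intermediate
21 | 2-{7,8-trans-8-[(E)-dec-8-en-1-yl]bicyclo[4.2.0]octa-2,4-dien-7-yl}acetaldehyde | C/C=C/CCCCCCC[C@@H]1[C@@H]2C=CC=C[C@@H]2[C@H]1CC=O | intermediate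
22 | methyl (E)-4-(dimethoxyphosphoryl)but-2-enoate | COC(=O)/C=C/CP(=O)(OC)OC | starting material
23 | methyl (2E,4E)-6-{7,8-trans-8-[(E)-dec-8-en-1-yl]bicyclo[4.2.0]octa-2,4-dien-7-yl}hexa-2,4-dienoate (decenyl endo, arm exo) | C/C=C/CCCCCCC[C@@H]1[C@@H]2C=CC=C[C@@H]2[C@H]1C/C=C/C=C/C(=O)OC | intermediate
24 | methyl (2E,4E)-6-{trans-8-[(E)-dec-8-en-1-yl]cycloocta-2,4,6-trien-1-yl}hexa-2,4-dienoate | C/C=C/CCCCCCC[C@@H]1/C=C\C=C/C=C\[C@H]1C/C=C/C=C/C(=O)OC | intermediate
25 | valence isomer of 23 with the decenyl group exo and the dienoate arm endo | C/C=C/CCCCCCC[C@@H]1[C@H]2C=CC=C[C@H]2[C@H]1C/C=C/C=C/C(=O)OC | intermediate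
26 | CNP0133550.1 | C/C=C/CCCCCCC[C@@H]1[C@H]2C=C[C@@H]3[C@@H]4[C@H]2[C@H]1C[C@H]4C=C[C@H]3C(=O)OC | target

**Step count and risks**

Total step count: 17. Longest linear sequence: 13 steps (steps 5–17 from maleic anhydride; equally steps 1–4 and 9–17 from oct-7-yn-1-ol).

Steps most likely to fail:

1. Step 9. Selection between the enantiotopic carbonyls may be poor on this cyclobutane-fused anhydride, the ring diene may divert the palladium, or β-hydride elimination may outrun reductive elimination. Fallback: the two tasks are separated. From anhydride 12, cinchona-alkaloid-mediated methanolysis (quinidine or quinine, MeOH, toluene, −55 °C) would give the 7-methyl 8-hydrogen monoester F1. Its free acid is converted into the S-ethyl thioester F2 (EtSH, EDC, DMAP). A Fukuyama coupling of F2 with (E)-non-7-enylzinc iodide F3 (from iodide 4, Zn dust, LiCl; PdCl2(PPh3)2, THF/toluene, rt) forms the same C–C bond and gives cis keto ester 14, where the route resumes with the methoxide equilibration to 15.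

2. Step 13. E2 elimination, attack of hydride at sulfur, or ionisation with cyclobutane ring expansion may compete with SN2 at the hindered secondary mesylate. Fallback: a hydrazone-based deoxygenation from keto ester 15. Condensation with TsNHNH2 gives the tosylhydrazone F4, which is reduced with catecholborane (CHCl3, 0 °C) and then NaOAc·3H2O (reflux) to the methyl ester F5. DIBAL-H (CH2Cl2, −78 °C) then returns to aldehyde 19. This path is held in reserve because the diazene it passes through may fragment the cyclobutane.

3. Step 8. The amidine base may open or enolise the anhydride during the double dehydrobromination, or the diene may begin to equilibrate through its cyclooctatriene form. Fallback: the diene is made by cycloaddition and extrusion instead of addition and elimination. From cyclobutene anhydride 8, heating with 2H-pyran-2-one (toluene, 110–140 °C) would give the bridged lactone F6 by [4+2] cycloaddition. Retro-[4+2] loss of CO2 from F6 gives anhydride 12 directly, bypassing steps 6–8.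

**Further compounds**

F1 | step 9 | 7,8-cis-7-(methoxycarbonyl)bicyclo[4.2.0]octa-2,4-diene-8-carboxylic acid (both exo) | O=C(O)[C@H]1[C@@H]2C=CC=C[C@@H]2[C@H]1C(=O)OC
F2 | step 9 | methyl 7,8-cis-8-[(ethylsulfanyl)carbonyl]bicyclo[4.2.0]octa-2,4-diene-7-carboxylate | CCSC(=O)[C@H]1[C@@H]2C=CC=C[C@@H]2[C@H]1C(=O)OC
F3 | step 9 | (E)-non-7-en-1-ylzinc iodide | C/C=C/CCCCCC[Zn]I
F4 | step 13 | tosylhydrazone of keto ester 15 | C/C=C/CCCCCCC(=NNS(=O)(=O)c1ccc(C)cc1)[C@@H]1[C@@H]2C=CC=C[C@@H]2[C@H]1C(=O)OC
F5 | step 13 | methyl 7,8-trans-8-[(E)-dec-8-en-1-yl]bicyclo[4.2.0]octa-2,4-diene-7-carboxylate | C/C=C/CCCCCCC[C@@H]1[C@@H]2C=CC=C[C@@H]2[C@H]1C(=O)OC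
F6 | step 8 | [4+2] adduct of 8 with 2H-pyran-2-one (bridged lactone; bridge configuration undefined) | O=C3[C@H]1[C@@H]2C4C=CC(OC4=O)[C@@H]2[C@H]1C(=O)O3
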